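**Plan**

- Retrosynthetic cuts, in order: (a) the bond between benzofuran C5 and the CH2 of the dihydrochalcone arm; (b) the C3–C(=O) bond of the ring aryl ketone; (c) C2–C3 of the dihydrofuran ring; (d) the ArO–CH2 ether bond.
- Enabling feature: the arm is C5–CH2–CH2–C(=O)Ar, so its carbonyl lies β to the carbon bound to C5 (a ketone homoenolate retron). C5 is para to the ring oxygen O1, so a bromide can be carried there from a commercial para-bromophenol building block. The homoenolate is stored as a strained 1-arylcyclopropanol, a temporary three-membered ring that is opened in the coupling itself.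
- Forward order: Mitsunobu ether, aryldiazoacetate, Rh(II) 1,5 C–H insertion (closes the dihydrofuran ring, cis), epimerisation to trans, Weinreb amide, ring aryl ketone, Pd homoenolate arylation (joins the second resorcinol ketone arm), global MOM removal.
- Stereochemistry: C2 (S) comes from the chiral dirhodium catalyst in the C–H insertion; C3 (S) comes from thermodynamic equilibration trans to the C2 aryl group; the fragment coupling creates no stereocentre.

Key step: step 11

Assumption (chemistry): in the C–H insertion the (R)-configured catalyst Rh2(R-PTTL)4 is taken to deliver the (2S) ring carbon; should the first run show the opposite sense, Rh2(S-PTTL)4 is used with no other change.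

**Route**

Step 1
Reactants: 1 4-(methoxymethoxy)benzaldehyde
Product: 2 [4-(methoxymethoxy)phenyl]methanol
Conditions: NaBH4, MeOH, 0 °C
Reagents that add atoms: none
Why: Borohydride reduction of an aryl aldehyde should give the benzylic alcohol cleanly and leave the MOM acetal untouched.

Step 2
Reactants: 2 [4-(methoxymethoxy)phenyl]methanol; 3 methyl 2-(5-bromo-2-hydroxyphenyl)acetate
Product: 4 methyl 2-[5-bromo-2-{[4-(methoxymethoxy)phenyl]methoxy}phenyl]acetate
Conditions: PPh3, DIAD, THF, 0 °C → rt
Reagents that add atoms: none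
Why: Mitsunobu etherification of the acidic phenol with a primary benzylic alcohol runs under neutral conditions, which avoids lactonisation of the 2-hydroxyphenylacetate and needs no labile p-alkoxybenzyl halide.

Step 3
Reactants: 4 methyl 2-[5-bromo-2-{[4-(methoxymethoxy)phenyl]methoxy}phenyl]acetate
Product: 5 methyl 2-[5-bromo-2-{[4-(methoxymethoxy)phenyl]methoxy}phenyl]-2-diazoacetate
Conditions: p-ABSA, DBU, MeCN, 0 °C → rt
Reagents that add atoms: 4-acetamidobenzenesulfonyl azide (p-ABSA), CC(=O)Nc1ccc(cc1)S(=O)(=O)N=[N+]=[N-]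
Why: Regitz diazo transfer to the aryl- and ester-activated CH2 is the standard entry to aryldiazoacetates (donor/acceptor carbene precursors).

Step 4
Reactants: 5 methyl 2-[5-bromo-2-{[4-(methoxymethoxy)phenyl]methoxy}phenyl]-2-diazoacetate
Product: 6 methyl (2S,3R)-5-bromo-2-[4-(methoxymethoxy)phenyl]-2,3-dihydro-1-benzofuran-3-carboxylate (cis)
Conditions: Rh2(R-PTTL)4 (1 mol %), toluene, −60 °C
Reagents that add atoms: none
Why: Rh(II)-carbenoid intramolecular 1,5 C–H insertion into the ether-activated p-alkoxybenzylic CH2 should close the dihydrofuran ring (C2–C3 bond) through a concerted three-centre transition state that gives the cis ester, the chiral carboxylate catalyst choosing between the two enantiotopic benzylic hydrogens and so setting C2 as S (C3 is corrected in step 5).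

Step 5
Reactants: 6 methyl (2S,3R)-5-bromo-2-[4-(methoxymethoxy)phenyl]-2,3-dihydro-1-benzofuran-3-carboxylate
Product: 7 methyl (2S,3S)-5-bromo-2-[4-(methoxymethoxy)phenyl]-2,3-dihydro-1-benzofuran-3-carboxylate (trans)
Conditions: NaOMe (0.2 equiv), MeOH, rt
Reagents that add atoms: none
Why: Base-mediated epimerisation through the ester enolate should move the C3 ester trans to the C2 aryl group under thermodynamic control, while C2 cannot scramble because loss of the phenoxide O1 would be the reverse of a 5-endo-trig closure (C2–O bond orthogonal to the enolate π system).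

Step 6
Reactants: 7 methyl (2S,3S)-5-bromo-2-[4-(methoxymethoxy)phenyl]-2,3-dihydro-1-benzofuran-3-carboxylate
Product: 8 (2S,3S)-5-bromo-N-methoxy-2-[4-(methoxymethoxy)phenyl]-N-methyl-2,3-dihydro-1-benzofuran-3-carboxamide
Conditions: MeNHOMe·HCl, i-PrMgCl, THF, −20 → 0 °C
Reagents that add atoms: N,O-dimethylhydroxylamine hydrochloride, CNOC.Cl
Why: Aminolysis of the methyl ester by the magnesium amide of N,O-dimethylhydroxylamine (Weinreb amide formation) runs at low temperature, where the electron-rich aryl bromide and the MOM ether are inert and C3 stays trans.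

Step 7
Reactants: 9 4-bromobenzene-1,3-diol
Product: 10 1-bromo-2,4-bis(methoxymethoxy)benzene
Conditions: MOMCl, i-Pr2NEt, CH2Cl2, 0 °C → rt
Reagents that add atoms: chloromethyl methyl ether (MOMCl), COCCl
Why: O-Alkylation of both phenols with MOMCl and Hünig's base (Williamson-type acetal formation) should give the bis-MOM ether, which later stabilises the aryllithium by chelation.

Step 8
Reactants: 8 (2S,3S)-5-bromo-N-methoxy-2-[4-(methoxymethoxy)phenyl]-N-methyl-2,3-dihydro-1-benzofuran-3-carboxamide; 10 1-bromo-2,4-bis(methoxymethoxy)benzene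
Product: 13 [(2S,3S)-5-bromo-2-[4-(methoxymethoxy)phenyl]-2,3-dihydro-1-benzofuran-3-yl][2,4-bis(methoxymethoxy)phenyl]methanone, via 2,4-bis(methoxymethoxy)phenyllithium 11 (not isolated), via lithium hemiaminal alkoxide 12 (not isolated)
Conditions: 10 (1.5 equiv), n-BuLi (1.45 equiv), THF, −78 °C; then 8, −78 → −40 °C; aq NH4Cl; then DBU (cat.), CH2Cl2, rt
Reagents that add atoms: none
Why: Bromine–lithium exchange gives an ortho-alkoxy-chelated aryllithium that adds once to the Weinreb amide (Weinreb ketone synthesis; the lithium chelate collapses only on work-up), is too stabilised to exchange with the unactivated C5 bromide, and the DBU wash returns any C3 epimer to the trans ketone.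

Step 9
Reactants: 14 methyl 2,4-dihydroxybenzoate
Product: 15 methyl 2,4-bis(methoxymethoxy)benzoate
Conditions: NaH, MOMCl, DMF, 0 °C → rt
Reagents that add atoms: chloromethyl methyl ether (MOMCl), COCCl
Why: O-Alkylation of both phenoxides with MOMCl should work once NaH has broken the hydrogen bond of the 2-OH to the ester.

Step 10
Reactants: 15 methyl 2,4-bis(methoxymethoxy)benzoate
Product: 16 1-[2,4-bis(methoxymethoxy)phenyl]cyclopropan-1-ol
Conditions: EtMgBr (3 equiv), Ti(OiPr)4 (20 mol %), THF, 0 °C → rt; aq NH4Cl
Reagents that add atoms: ethylmagnesium bromide, CC[Mg]Br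
Why: Kulinkovich cyclopropanation, in which the titanacyclopropane formed from EtMgBr and Ti(OiPr)4 acts as a 1,2-dicarbanion toward the ester, should give the 1-arylcyclopropanol that stores the ketone homoenolate.

Step 11
Reactants: 13 [(2S,3S)-5-bromo-2-[4-(methoxymethoxy)phenyl]-2,3-dihydro-1-benzofuran-3-yl][2,4-bis(methoxymethoxy)phenyl]methanone; 16 1-[2,4-bis(methoxymethoxy)phenyl]cyclopropan-1-ol
Product: 17 1-[2,4-bis(methoxymethoxy)phenyl]-3-[(2S,3S)-3-[2,4-bis(methoxymethoxy)benzoyl]-2-[4-(methoxymethoxy)phenyl]-2,3-dihydro-1-benzofuran-5-yl]propan-1-one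
Conditions: 16 (1.5 equiv), Pd(OAc)2 (5 mol %), XPhos (10 mol %), Cs2CO3 (2 equiv), toluene, 80 °C
Reagents that add atoms: none
Why: Oxidative addition of Pd(0)/XPhos into the C5–Br bond of 13 is followed by exchange of bromide for the caesium cyclopropoxide of 16, strain-driven β-carbon elimination of either of the two equivalent ring C–C bonds to a C,O-chelated palladium homoenolate Ar–Pd–CH2CH2C(=O)Ar', and C(sp2)–C(sp3) reductive elimination, which forms the C5–CH2 bond and releases the arm ketone at its final oxidation level. The closest known reaction type is the Pd-catalysed cross-coupling of cyclopropanol-derived ketone homoenolates with aryl bromides. No ring is closed; the temporary cyclopropane is opened (β-carbon elimination, the reverse of a 3-exo closure) and is thereby removed in the same event. No stereocentre is created: C2 is not touched, and C3, the only centre that carbonate could enolise, already has its thermodynamic trans arrangement and cannot take C2 with it because expulsion of O1 would be the reverse of a 5-endo-trig closure. The step needs reductive elimination to outrun β-hydride elimination of the homoenolate (secured by the bulky biaryl phosphine and the C,O-chelate) and chemoselectivity over ketone α-arylation (the only acidic C–H of 13, at C3, is tertiary and flanked by two aryl-bearing carbons, and the excess cyclopropanol should outcompete the α-CH2 of the product).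

Step 12
Reactants: 17 1-[2,4-bis(methoxymethoxy)phenyl]-3-[(2S,3S)-3-[2,4-bis(methoxymethoxy)benzoyl]-2-[4-(methoxymethoxy)phenyl]-2,3-dihydro-1-benzofuran-5-yl]propan-1-one
Product: 18 1-(2,4-dihydroxyphenyl)-3-[(2S,3S)-3-(2,4-dihydroxybenzoyl)-2-(4-hydroxyphenyl)-2,3-dihydro-1-benzofuran-5-yl]propan-1-one
Conditions: HCl (3 M in MeOH), THF, 40 °C
Reagents that add atoms: none
Why: Acid-catalysed acetal methanolysis should remove all five MOM groups as dimethoxymethane, while the benzylic C2–O bond is shielded from ionisation by the electron-withdrawing C3 acyl group and C3, if it enolises, returns to the trans configuration.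

**Compound list**

1 | 4-(methoxymethoxy)benzaldehyde | O=Cc1ccc(OCOC)cc1 | starting material
2 | [4-(methoxymethoxy)phenyl]methanol | OCc1ccc(OCOC)cc1 | intermediate
3 | methyl 2-(5-bromo-2-hydroxyphenyl)acetate | COC(=O)Cc1cc(Br)ccc1O | starting material
4 | methyl 2-[5-bromo-2-{[4-(methoxymethoxy)phenyl]methoxy}phenyl]acetate | COC(=O)Cc1cc(Br)ccc1OCc1ccc(OCOC)cc1 | intermediate
5 | methyl 2-[5-bromo-2-{[4-(methoxymethoxy)phenyl]methoxy}phenyl]-2-diazoacetate | COC(=O)C(=[N+]=[N-])c1cc(Br)ccc1OCc1ccc(OCOC)cc1 | intermediate
6 | methyl (2S,3R)-5-bromo-2-[4-(methoxymethoxy)phenyl]-2,3-dihydro-1-benzofuran-3-carboxylate (cis) | Brc1ccc2c(c1)[C@@H](C(=O)OC)[C@@H](c1ccc(OCOC)cc1)O2 | intermediate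
7 | methyl (2S,3S)-5-bromo-2-[4-(methoxymethoxy)phenyl]-2,3-dihydro-1-benzofuran-3-carboxylate (trans) | Brc1ccc2c(c1)[C@H](C(=O)OC)[C@@H](c1ccc(OCOC)cc1)O2 | intermediate
8 | (2S,3S)-5-bromo-N-methoxy-2-[4-(methoxymethoxy)phenyl]-N-methyl-2,3-dihydro-1-benzofuran-3-carboxamide | Brc1ccc2c(c1)[C@H](C(=O)N(C)OC)[C@@H](c1ccc(OCOC)cc1)O2 | intermediate
9 | 4-bromobenzene-1,3-diol | Oc1ccc(Br)c(O)c1 | starting material
10 | 1-bromo-2,4-bis(methoxymethoxy)benzene | COCOc1ccc(Br)c(OCOC)c1 | intermediate
11 | 2,4-bis(methoxymethoxy)phenyllithium | [Li]c1ccc(OCOC)cc1OCOC | intermediate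
12 | lithium hemiaminal alkoxide (tetrahedral adduct of 11 with 8, carbinol carbon unassigned) | Brc1ccc2c(c1)[C@H](C([O-])(N(C)OC)c1ccc(OCOC)cc1OCOC)[C@@H](c1ccc(OCOC)cc1)O2.[Li+] | intermediate
13 | [(2S,3S)-5-bromo-2-[4-(methoxymethoxy)phenyl]-2,3-dihydro-1-benzofuran-3-yl][2,4-bis(methoxymethoxy)phenyl]methanone | Brc1ccc2c(c1)[C@H](C(=O)c1ccc(OCOC)cc1OCOC)[C@@H](c1ccc(OCOC)cc1)O2 | intermediate
14 | methyl 2,4-dihydroxybenzoate | COC(=O)c1ccc(O)cc1O | starting material
15 | methyl 2,4-bis(methoxymethoxy)benzoate | COC(=O)c1ccc(OCOC)cc1OCOC | intermediate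
16 | 1-[2,4-bis(methoxymethoxy)phenyl]cyclopropan-1-ol | OC1(CC1)c1ccc(OCOC)cc1OCOC | intermediate
17 | 1-[2,4-bis(methoxymethoxy)phenyl]-3-[(2S,3S)-3-[2,4-bis(methoxymethoxy)benzoyl]-2-[4-(methoxymethoxy)phenyl]-2,3-dihydro-1-benzofuran-5-yl]propan-1-one | O=C(CCc1ccc2c(c1)[C@H](C(=O)c1ccc(OCOC)cc1OCOC)[C@@H](c1ccc(OCOC)cc1)O2)c1ccc(OCOC)cc1OCOC | intermediate
18 | 1-(2,4-dihydroxyphenyl)-3-[(2S,3S)-3-(2,4-dihydroxybenzoyl)-2-(4-hydroxyphenyl)-2,3-dihydro-1-benzofuran-5-yl]propan-1-one | O=C(CCc1ccc2c(c1)[C@H](C(=O)c1ccc(O)cc1O)[C@@H](c1ccc(O)cc1)O2)c1ccc(O)cc1O | target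

**Count and risks**

Total step count: 12. Longest linear sequence: 9 steps (steps 1, 2, 3, 4, 5, 6, 8, 11, 12).

Steps most likely to fail:

1. Step 11. The palladium homoenolate may undergo β-hydride elimination faster than reductive elimination, which would give hydrodebromination of the benzofuran and an aryl vinyl ketone instead of the coupled product. Fallback, setting out from 13 (with 10 as the source of the partner) and coming back at 17: the aryllithium 11 is generated from 10 as in step 8 and added to acrolein (THF, −78 °C) to give 1-[2,4-bis(methoxymethoxy)phenyl]prop-2-en-1-ol F1. A ligand-free phase-transfer Heck reaction of 13 with F1 (Pd(OAc)2, n-Bu4NCl, NaHCO3, DMF, 90 °C) then inserts the aryl group at the terminal alkene carbon, and β-hydride elimination toward the carbinol C–H followed by enol–ketone tautomerisation delivers 17 directly. In this variant β-hydride elimination is the productive step, and the base is only hydrogen carbonate.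

2. Step 8. The aryllithium may deprotonate C3 (α to the amide and benzylic) instead of adding, which would stall conversion and erode the trans relationship, or slow halogen–metal exchange at C5 may occur. Fallback, setting out from 7 and coming back at 13: DIBAL-H (CH2Cl2, −78 → 0 °C) reduces 7 to [(2S,3R)-5-bromo-2-[4-(methoxymethoxy)phenyl]-2,3-dihydro-1-benzofuran-3-yl]methanol F2. Dess–Martin periodinane oxidises it to (2S,3S)-5-bromo-2-[4-(methoxymethoxy)phenyl]-2,3-dihydro-1-benzofuran-3-carbaldehyde F3, which is used at once. The aryllithium 11 adds to the aldehyde at −78 °C, faster than enolisation, to give [(2S,3R)-5-bromo-2-[4-(methoxymethoxy)phenyl]-2,3-dihydro-1-benzofuran-3-yl][2,4-bis(methoxymethoxy)phenyl]methanol F4 as a mixture of carbinol epimers. A second Dess–Martin oxidation converges both epimers on ketone 13.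

3. Step 4. Facial discrimination by the catalyst may be insufficient, or the sense of induction may be opposite to the assumption, and carbene dimerisation or arene cyclopropanation may compete with the 1,5-insertion. Fallback, setting out from 5 and coming back at 7: the insertion is run with achiral Rh2(OAc)4 (CH2Cl2, rt), which gives 6 together with its mirror image, methyl (2R,3S)-5-bromo-2-[4-(methoxymethoxy)phenyl]-2,3-dihydro-1-benzofuran-3-carboxylate F5. Equilibration with NaOMe in MeOH as in step 5 turns the mixture into 7 together with methyl (2R,3R)-5-bromo-2-[4-(methoxymethoxy)phenyl]-2,3-dihydro-1-benzofuran-3-carboxylate F6. Preparative chromatography on a chiral stationary phase (supercritical CO2/MeOH) removes F6 and supplies enantiopure 7.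

**Further compounds**

F1 | step 11 | 1-[2,4-bis(methoxymethoxy)phenyl]prop-2-en-1-ol | C=CC(O)c1ccc(OCOC)cc1OCOC
F2 | step 8 | [(2S,3R)-5-bromo-2-[4-(methoxymethoxy)phenyl]-2,3-dihydro-1-benzofuran-3-yl]methanol | Brc1ccc2c(c1)[C@H](CO)[C@@H](c1ccc(OCOC)cc1)O2
F3 | step 8 | (2S,3S)-5-bromo-2-[4-(methoxymethoxy)phenyl]-2,3-dihydro-1-benzofuran-3-carbaldehyde | Brc1ccc2c(c1)[C@H](C=O)[C@@H](c1ccc(OCOC)cc1)O2
F4 | step 8 | [(2S,3R)-5-bromo-2-[4-(methoxymethoxy)phenyl]-2,3-dihydro-1-benzofuran-3-yl][2,4-bis(methoxymethoxy)phenyl]methanol | Brc1ccc2c(c1)[C@H](C(O)c1ccc(OCOC)cc1OCOC)[C@@H](c1ccc(OCOC)cc1)O2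
F5 | step 4 | methyl (2R,3S)-5-bromo-2-[4-(methoxymethoxy)phenyl]-2,3-dihydro-1-benzofuran-3-carboxylate | Brc1ccc2c(c1)[C@H](C(=O)OC)[C@H](c1ccc(OCOC)cc1)O2
F6 | step 4 | methyl (2R,3R)-5-bromo-2-[4-(methoxymethoxy)phenyl]-2,3-dihydro-1-benzofuran-3-carboxylate | Brc1ccc2c(c1)[C@@H](C(=O)OC)[C@H](c1ccc(OCOC)cc1)O2
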